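**Plan**

- Ring letters: A (benzo) and C (pyranone) of the 5,7-dihydroxychromone; B the central anisole (C1' on C2 of ring C, C2' on C8, OMe on C4'); D (benzo) and E (pyranone) of the 5-hydroxy-7-methoxyflavone; F the 4-methoxyphenyl group.
- Enabling feature: ring D is a phloroglucinol ring whose three oxygens differ (pyran oxygen on C8a, OMe on C7, OH on C5) and whose C8 carries the hindered ring B. A 4-aryl-3-methoxycyclobutenone and ethoxyacetylene build this ring with C8a–OH free, C7–OMe and C5–OEt already in place.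
- Cuts: ring E at O1–C2 and C4–C4a (ynone closure after C4a formylation); ring C at O1–C2 and C2–C3 (cyclodehydration, Claisen opening of a C1'–CO–O–C8a lactone made by carbonylation of C1'–Br); ring D at C4a–C8a, C5–C6 and C8–C8a (benzannulation); the cyclobutenone at its two ketene–alkyne bonds.
- Forward order: cyclobutenone, ring D, lactone bridge, ring C joined to ring A, ring E with ring F, then removal of two benzyl ethers and the C5 ethyl ether.
- Stereochemistry: the target has no stereocentre. The racemic C4 of the cyclobutenone and the carbinol carbon of the propargylic alcohol are erased by aromatization and oxidation. The C8–C2' bond comes from the arylacetic acid and is never made by coupling.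

Key step: step 4

Assumption: the SMILES gives no configuration for the C8–C2' biaryl axis, so no axial control is attempted and the material is taken as racemic about that axis.

**Route**

Step 1
Reactants: 1 2-(2-bromo-5-methoxyphenyl)acetic acid
Product: 2 2-(2-bromo-5-methoxyphenyl)acetyl chloride
Conditions: (COCl)2 (1.3 equiv), DMF (cat.), CH2Cl2, 0 °C to rt; concentrate
Reagents that add atoms: oxalyl chloride, O=C(Cl)C(Cl)=O
Why: Acid chloride formation with oxalyl chloride under DMF catalysis (Vilsmeier-type activation) is routine for arylacetic acids and leaves the aryl bromide and the methyl ether untouched.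

Step 2
Reactants: 3 chloroacetaldehyde dimethyl acetal
Product: 5 methoxyacetylene, via sodium methoxyacetylide 4 (not isolated)
Conditions: NaNH2 (3 equiv), liquid NH3, −33 °C; NH3 evaporated; saturated aqueous NH4Cl, −20 °C; distilled into a −78 °C trap, kept as a cold CH2Cl2 solution
Reagents that add atoms: none
Why: Twofold base-induced elimination from the chloroacetal (loss of methanol and of HCl) gives the sodium acetylide, which is protonated on work-up; this is the standard dehydrohalogenation route to alkoxyacetylenes.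

Step 3
Reactants: 2 2-(2-bromo-5-methoxyphenyl)acetyl chloride; 5 methoxyacetylene
Product: 7 racemic 4-(2-bromo-5-methoxyphenyl)-3-methoxycyclobut-2-en-1-one, via arylketene 6 (not isolated)
Conditions: 5 (3 equiv), Et3N (1.2 equiv, added over 2 h), CH2Cl2, −20 °C to rt, closed vessel
Reagents that add atoms: none
Why: Dehydrochlorination gives the arylketene, which undergoes a ketene–ynol ether [2+2] cycloaddition in which the electrophilic ketene carbonyl carbon bonds to the nucleophilic unsubstituted alkyne carbon, so OMe ends on C3 and the aryl group on C4; slow amine addition keeps the ketene dilute against dimerization, and the C4 stereocentre forms as a racemate that step 4 erases.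

Step 4
Reactants: 7 racemic 4-(2-bromo-5-methoxyphenyl)-3-methoxycyclobut-2-en-1-one; 8 ethoxyacetylene
Product: 13 2-(2-bromo-5-methoxyphenyl)-5-ethoxy-3-methoxyphenol, via vinylketene 9 (not isolated), via vinylcyclobutenone 10 (not isolated), via dienylketene 11 (not isolated), via cyclohexadienone 12 (not isolated)
Conditions: 8 (5 equiv, solution in hexanes), toluene, 80 °C, sealed tube
Reagents that add atoms: none
Why: On heating, 7 opens by a conrotatory four-electron electrocyclic reaction (breaking the future C8–C8a bond) to vinylketene 9, whose ketene C=C adds to the ynol ether in a [2+2] cycloaddition that forms C4a–C8a and C5–C6 and gives vinylcyclobutenone 10. A second four-electron opening gives dienylketene 11, and a disrotatory six-electron electrocyclization re-forms C8–C8a and closes ring D as cyclohexadienone 12, which tautomerizes to phenol 13. The closest known reaction type is the Danheiser benzannulation of cyclobutenones with alkoxyacetylenes, which gives 3-alkoxyphenols; ring D, the only ring formed, closes by this 6π electrocyclization of a dienylketene. No stereocentre results, because the sp3 carbon C8 of 12 becomes aromatic. The step needs regioselectivity in the [2+2] addition, and the polarization of the partners secures it (electrophilic ketene carbonyl carbon to the nucleophilic terminal alkyne carbon), so OEt ends on C5 para to ring B and the free OH on C8a. It also needs 9 to be trapped before it closes onto ring B to a naphthol; outward rotation of the aryl group during opening places it anti to the ketene, and the excess electron-rich alkyne should intercept 9 first.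

Step 5
Reactants: 13 2-(2-bromo-5-methoxyphenyl)-5-ethoxy-3-methoxyphenol
Product: 14 3-ethoxy-1,9-dimethoxy-6H-benzo[c]chromen-6-one
Conditions: Pd(OAc)2 (5 mol %), Xantphos (6 mol %), CO (1 atm), Et3N (3 equiv), toluene, 100 °C
Reagents that add atoms: carbon monoxide, [C-]#[O+]
Why: Oxidative addition of zerovalent palladium into C1'–Br, CO insertion and capture of the acylpalladium by the neighbouring C8a–OH close a six-membered lactone, the Pd-catalysed carbonylative lactonization known for 2'-bromobiaryl-2-ols.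

Step 6
Reactants: 15 2',4',6'-trihydroxyacetophenone
Product: 16 1-[2,4-bis(benzyloxy)-6-hydroxyphenyl]ethan-1-one
Conditions: BnBr (2.1 equiv), K2CO3 (2.2 equiv), DMF, rt
Reagents that add atoms: benzyl bromide, BrCc1ccccc1
Why: Williamson etherification alkylates the para and one ortho hydroxyl, and the remaining ortho hydroxyl stays free because it is held in a hydrogen bond to the acetyl carbonyl.

Step 7
Reactants: 14 3-ethoxy-1,9-dimethoxy-6H-benzo[c]chromen-6-one; 16 1-[2,4-bis(benzyloxy)-6-hydroxyphenyl]ethan-1-one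
Product: 17 1-[2,4-bis(benzyloxy)-6-hydroxyphenyl]-3-[2-(4-ethoxy-2-hydroxy-6-methoxyphenyl)-4-methoxyphenyl]propane-1,3-dione
Conditions: 16 (1.2 equiv), LiN(SiMe3)2 (3.8 equiv), THF, −78 to −10 °C; then 14, −78 °C to rt; aqueous NH4Cl
Reagents that add atoms: none
Why: Crossed Claisen condensation in which the methyl-ketone enolate of the dilithiated hydroxyacetophenone attacks the aryl-ester carbonyl of the lactone, the C8a phenoxide leaves, and deprotonation of the 1,3-diketone drives the equilibrium, as in the acylation of 2'-hydroxyacetophenone dianions on the way to flavones.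

Step 8
Reactants: 17 1-[2,4-bis(benzyloxy)-6-hydroxyphenyl]-3-[2-(4-ethoxy-2-hydroxy-6-methoxyphenyl)-4-methoxyphenyl]propane-1,3-dione
Product: 18 5,7-bis(benzyloxy)-2-[2-(4-ethoxy-2-hydroxy-6-methoxyphenyl)-4-methoxyphenyl]-4H-chromen-4-one
Conditions: TsOH·H2O (0.3 equiv), toluene, 90 °C
Reagents that add atoms: none
Why: Acid-catalysed cyclodehydration of the 2'-hydroxy-1,3-diketone through the ring A hydroxyl gives the γ-pyrone ring C, the thermodynamic product under these reversible conditions, so an enol ether formed through the C8a hydroxyl should revert.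

Step 9
Reactants: 18 5,7-bis(benzyloxy)-2-[2-(4-ethoxy-2-hydroxy-6-methoxyphenyl)-4-methoxyphenyl]-4H-chromen-4-one
Product: 20 3-{2-[5,7-bis(benzyloxy)-4-oxo-4H-chromen-2-yl]-5-methoxyphenyl}-6-ethoxy-2-hydroxy-4-methoxybenzaldehyde, via hydroxymethylphenol 19 (not isolated)
Conditions: MgCl2 (2 equiv), Et3N (4 equiv), (CH2O)n (6 equiv), MeCN, reflux
Reagents that add atoms: paraformaldehyde (as formaldehyde), C=O
Why: Magnesium-mediated ortho-formylation (Casnati–Skattebøl reaction) delivers formaldehyde inside the magnesium phenoxide chelate to C4a, the only free ortho position, and a second formaldehyde oxidizes the benzylic alkoxide by hydride transfer, so C6 and ring A stay untouched.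

Step 10
Reactants: 20 3-{2-[5,7-bis(benzyloxy)-4-oxo-4H-chromen-2-yl]-5-methoxyphenyl}-6-ethoxy-2-hydroxy-4-methoxybenzaldehyde; 21 4-ethynylanisole
Product: 23 5,7-bis(benzyloxy)-2-(2-{4-ethoxy-2-hydroxy-3-[1-hydroxy-3-(4-methoxyphenyl)prop-2-yn-1-yl]-6-methoxyphenyl}-4-methoxyphenyl)-4H-chromen-4-one (racemic at the carbinol carbon), via lithium acetylide 22 (not isolated)
Conditions: 21 (3 equiv), n-BuLi (2.8 equiv), THF, −78 °C; then 20, −78 to −20 °C; aqueous NH4Cl
Reagents that add atoms: none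
Why: 1,2-Addition of a lithium acetylide to the aldehyde after the first equivalent has formed the lithium phenoxide; at low temperature the aldehyde should react well before the vinylogous-ester carbonyl of ring C, and the new carbinol stereocentre, formed without control, is erased in step 11.

Step 11
Reactants: 23 5,7-bis(benzyloxy)-2-(2-{4-ethoxy-2-hydroxy-3-[1-hydroxy-3-(4-methoxyphenyl)prop-2-yn-1-yl]-6-methoxyphenyl}-4-methoxyphenyl)-4H-chromen-4-one
Product: 24 5,7-bis(benzyloxy)-2-(2-{4-ethoxy-2-hydroxy-6-methoxy-3-[3-(4-methoxyphenyl)prop-2-ynoyl]phenyl}-4-methoxyphenyl)-4H-chromen-4-one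
Conditions: MnO2 (activated, 15 equiv), CH2Cl2, rt
Reagents that add atoms: none
Why: Activated MnO2 oxidizes benzylic–propargylic alcohols selectively to ynones and should leave the phenol, the ethers and ring C alone.

Step 12
Reactants: 24 5,7-bis(benzyloxy)-2-(2-{4-ethoxy-2-hydroxy-6-methoxy-3-[3-(4-methoxyphenyl)prop-2-ynoyl]phenyl}-4-methoxyphenyl)-4H-chromen-4-one
Product: 26 5,7-bis(benzyloxy)-2-{2-[5-ethoxy-7-methoxy-2-(4-methoxyphenyl)-4-oxo-4H-chromen-8-yl]-4-methoxyphenyl}-4H-chromen-4-one, via aminoenone 25 (not isolated)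
Conditions: Et2NH (5 equiv), EtOH–THF, 50 °C
Reagents that add atoms: none
Why: Conjugate addition of the secondary amine to the ynone gives a β-aminoenone, and intramolecular addition–elimination by the C8a hydroxyl closes ring E in the 6-endo sense (an oxa-Michael route to flavones), which avoids 5-exo closure to an aurone.

Step 13
Reactants: 26 5,7-bis(benzyloxy)-2-{2-[5-ethoxy-7-methoxy-2-(4-methoxyphenyl)-4-oxo-4H-chromen-8-yl]-4-methoxyphenyl}-4H-chromen-4-one
Product: 27 5,7-dihydroxy-2-{2-[5-hydroxy-7-methoxy-2-(4-methoxyphenyl)-4-oxo-4H-chromen-8-yl]-4-methoxyphenyl}-4H-chromen-4-one (CNP0114008.0)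
Conditions: BCl3 (10 equiv), C6HMe5 (6 equiv), CH2Cl2, −78 °C to rt; H2O
Reagents that add atoms: none
Why: Lewis-acid ether cleavage in which BCl3 removes both benzyl groups (benzyl cation trapped by pentamethylbenzene) and, through a six-membered chelate with the C4 carbonyl of ring E, the peri C5 ethyl ether, whereas the methyl ethers on C7, on C4' of ring B and on ring F have no neighbouring carbonyl and should survive.

**Compound list**

1 | 2-(2-bromo-5-methoxyphenyl)acetic acid | COc1ccc(Br)c(CC(O)=O)c1 | starting material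
2 | 2-(2-bromo-5-methoxyphenyl)acetyl chloride | COc1ccc(Br)c(CC(Cl)=O)c1 | intermediate
3 | chloroacetaldehyde dimethyl acetal (2-chloro-1,1-dimethoxyethane) | COC(CCl)OC | starting material
4 | sodium methoxyacetylide | [Na+].[C-]#COC | intermediate
5 | methoxyacetylene (methoxyethyne) | COC#C | intermediate
6 | (2-bromo-5-methoxyphenyl)ketene | COc1ccc(Br)c(C=C=O)c1 | intermediate
7 | racemic 4-(2-bromo-5-methoxyphenyl)-3-methoxycyclobut-2-en-1-one | COC1=CC(=O)C1c1cc(OC)ccc1Br | intermediate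
8 | ethoxyacetylene (ethoxyethyne) | CCOC#C | starting material
9 | (3Z)-4-(2-bromo-5-methoxyphenyl)-3-methoxybuta-1,3-dien-1-one (vinylketene, aryl anti to the ketene) | O=C=C/C(OC)=C/c1cc(OC)ccc1Br | intermediate
10 | racemic 4-[(Z)-2-(2-bromo-5-methoxyphenyl)-1-methoxyethenyl]-3-ethoxycyclobut-2-en-1-one | CCOC1=CC(=O)C1/C(OC)=C/c1cc(OC)ccc1Br | intermediate
11 | (3E,5Z)-6-(2-bromo-5-methoxyphenyl)-3-ethoxy-5-methoxyhexa-1,3,5-trien-1-one (dienylketene) | O=C=C/C(OCC)=C\C(OC)=C\c1cc(OC)ccc1Br | intermediate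
12 | racemic 6-(2-bromo-5-methoxyphenyl)-3-ethoxy-5-methoxycyclohexa-2,4-dien-1-one | CCOC1=CC(=O)C(c2cc(OC)ccc2Br)C(OC)=C1 | intermediate
13 | 2-(2-bromo-5-methoxyphenyl)-5-ethoxy-3-methoxyphenol | CCOc1cc(O)c(-c2cc(OC)ccc2Br)c(OC)c1 | intermediate
14 | 3-ethoxy-1,9-dimethoxy-6H-benzo[c]chromen-6-one | CCOc1cc2OC(=O)c3ccc(OC)cc3-c2c(OC)c1 | intermediate
15 | 2',4',6'-trihydroxyacetophenone | CC(=O)c1c(O)cc(O)cc1O | starting material
16 | 1-[2,4-bis(benzyloxy)-6-hydroxyphenyl]ethan-1-one | CC(=O)c1c(O)cc(OCc2ccccc2)cc1OCc1ccccc1 | intermediate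
17 | 1-[2,4-bis(benzyloxy)-6-hydroxyphenyl]-3-[2-(4-ethoxy-2-hydroxy-6-methoxyphenyl)-4-methoxyphenyl]propane-1,3-dione | CCOc1cc(O)c(-c2cc(OC)ccc2C(=O)CC(=O)c2c(O)cc(OCc3ccccc3)cc2OCc2ccccc2)c(OC)c1 | intermediate
18 | 5,7-bis(benzyloxy)-2-[2-(4-ethoxy-2-hydroxy-6-methoxyphenyl)-4-methoxyphenyl]-4H-chromen-4-one | CCOc1cc(O)c(-c2cc(OC)ccc2-c2cc(=O)c3c(OCc4ccccc4)cc(OCc4ccccc4)cc3o2)c(OC)c1 | intermediate
19 | 5,7-bis(benzyloxy)-2-{2-[4-ethoxy-2-hydroxy-3-(hydroxymethyl)-6-methoxyphenyl]-4-methoxyphenyl}-4H-chromen-4-one | CCOc1cc(OC)c(-c2cc(OC)ccc2-c2cc(=O)c3c(OCc4ccccc4)cc(OCc4ccccc4)cc3o2)c(O)c1CO | intermediate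
20 | 3-{2-[5,7-bis(benzyloxy)-4-oxo-4H-chromen-2-yl]-5-methoxyphenyl}-6-ethoxy-2-hydroxy-4-methoxybenzaldehyde | CCOc1cc(OC)c(-c2cc(OC)ccc2-c2cc(=O)c3c(OCc4ccccc4)cc(OCc4ccccc4)cc3o2)c(O)c1C=O | intermediate
21 | 4-ethynylanisole | C#Cc1ccc(OC)cc1 | starting material
22 | lithium (4-methoxyphenyl)acetylide | [Li+].[C-]#Cc1ccc(OC)cc1 | intermediate
23 | 5,7-bis(benzyloxy)-2-(2-{4-ethoxy-2-hydroxy-3-[1-hydroxy-3-(4-methoxyphenyl)prop-2-yn-1-yl]-6-methoxyphenyl}-4-methoxyphenyl)-4H-chromen-4-one (racemic at the carbinol carbon) | CCOc1cc(OC)c(-c2cc(OC)ccc2-c2cc(=O)c3c(OCc4ccccc4)cc(OCc4ccccc4)cc3o2)c(O)c1C(O)C#Cc1ccc(OC)cc1 | intermediate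
24 | 5,7-bis(benzyloxy)-2-(2-{4-ethoxy-2-hydroxy-6-methoxy-3-[3-(4-methoxyphenyl)prop-2-ynoyl]phenyl}-4-methoxyphenyl)-4H-chromen-4-one | CCOc1cc(OC)c(-c2cc(OC)ccc2-c2cc(=O)c3c(OCc4ccccc4)cc(OCc4ccccc4)cc3o2)c(O)c1C(=O)C#Cc1ccc(OC)cc1 | intermediate
25 | 5,7-bis(benzyloxy)-2-(2-{3-[(2E)-3-(diethylamino)-3-(4-methoxyphenyl)prop-2-enoyl]-4-ethoxy-2-hydroxy-6-methoxyphenyl}-4-methoxyphenyl)-4H-chromen-4-one | CCOc1cc(OC)c(-c2cc(OC)ccc2-c2cc(=O)c3c(OCc4ccccc4)cc(OCc4ccccc4)cc3o2)c(O)c1C(=O)/C=C(/N(CC)CC)c1ccc(OC)cc1 | intermediate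
26 | 5,7-bis(benzyloxy)-2-{2-[5-ethoxy-7-methoxy-2-(4-methoxyphenyl)-4-oxo-4H-chromen-8-yl]-4-methoxyphenyl}-4H-chromen-4-one | CCOc1cc(OC)c(-c2cc(OC)ccc2-c2cc(=O)c3c(OCc4ccccc4)cc(OCc4ccccc4)cc3o2)c2oc(-c3ccc(OC)cc3)cc(=O)c12 | intermediate
27 | 5,7-dihydroxy-2-{2-[5-hydroxy-7-methoxy-2-(4-methoxyphenyl)-4-oxo-4H-chromen-8-yl]-4-methoxyphenyl}-4H-chromen-4-one (CNP0114008.0) | COc1ccc(-c2cc(=O)c3c(O)cc(OC)c(-c4cc(OC)ccc4-c4cc(=O)c5c(O)cc(O)cc5o4)c3o2)cc1 | target

**Step count and risks**

Total steps: 13. Longest linear sequence: 11 steps (steps 1, 3, 4, 5, 7, 8, 9, 10, 11, 12, 13, from acid 1); steps 2 and 6 are one-step side branches.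

Risk 1, step 4. Vinylketene 9 may close onto ring B at C3', which the C4' methoxy group activates, giving a naphthol. It may also acylate phenol 13 before the alkyne traps it. The fallback moves the aryl group from the four-membered ring to the alkyne, so no aryl-substituted vinylketene is formed. It sets out from ethoxyacetylene 8 and methoxyacetylene 5.
- Ketene gas and 8 would give 3-ethoxycyclobut-2-en-1-one F1 by [2+2] cycloaddition.
- Sonogashira coupling of 5 with 4-bromo-3-iodoanisole (PdCl2(PPh3)2, CuI, Et3N, at the C–I bond only) would give 1-bromo-4-methoxy-2-(methoxyethynyl)benzene F2.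
- Heating F1 with F2 in toluene should open F1 to 3-ethoxybuta-1,3-dien-1-one F3.
- [2+2] addition of F3 to F2 (ketene carbonyl carbon to the aryl-bearing alkyne carbon) would give 2-(2-bromo-5-methoxyphenyl)-4-(1-ethoxyethenyl)-3-methoxycyclobut-2-en-1-one F4.
- Opening to the dienylketene (3E)-2-(2-bromo-5-methoxyphenyl)-5-ethoxy-3-methoxyhexa-1,3,5-trien-1-one F5 and six-electron closure to 2-(2-bromo-5-methoxyphenyl)-5-ethoxy-3-methoxycyclohexa-2,4-dien-1-one F6 lead by tautomerization back to phenol 13.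

Risk 2, step 7. Attack of the hindered dianion on the lactone carbonyl may be slow or may reverse by retro-Claisen cleavage to 14. In step 8 the closure may then run through the C8a hydroxyl. The fallback replaces lactone opening by an intermolecular palladium-catalysed carbonylative ketone arylation with C8a–OH masked. It sets out from phenol 13.
- MOMCl and i-Pr2NEt would give 1-bromo-2-[4-ethoxy-2-methoxy-6-(methoxymethoxy)phenyl]-4-methoxybenzene F7.
- Carbonylative α-arylation of 16 with F7 (Pd(OAc)2, 1,4-bis(diphenylphosphino)butane, DBU, CO, DMSO, 110 °C) would give the MOM-protected diketone 1-[2,4-bis(benzyloxy)-6-hydroxyphenyl]-3-{2-[4-ethoxy-2-methoxy-6-(methoxymethoxy)phenyl]-4-methoxyphenyl}propane-1,3-dione F8.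
- HCl in MeOH–THF would close ring C and remove the MOM group in one operation, returning to the route at 18.

Risk 3, step 10. The acetylide may attack the C4 carbonyl of ring C, or the addition may stall at the electron-rich phenoxide aldehyde. The fallback builds ring E before ring C, so no chromone is present when the acetylide is added. It sets out from phenol 13.
- The formylation of step 9 would give, through 2-(2-bromo-5-methoxyphenyl)-5-ethoxy-6-(hydroxymethyl)-3-methoxyphenol F9, 3-(2-bromo-5-methoxyphenyl)-6-ethoxy-2-hydroxy-4-methoxybenzaldehyde F10.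
- Lithium acetylide 22 would give the racemic propargylic alcohol 1-[3-(2-bromo-5-methoxyphenyl)-6-ethoxy-2-hydroxy-4-methoxyphenyl]-3-(4-methoxyphenyl)prop-2-yn-1-ol F11.
- MnO2 would give the ynone 1-[3-(2-bromo-5-methoxyphenyl)-6-ethoxy-2-hydroxy-4-methoxyphenyl]-3-(4-methoxyphenyl)prop-2-yn-1-one F12.
- Et2NH would close ring E through the aminoenone (2E)-1-[3-(2-bromo-5-methoxyphenyl)-6-ethoxy-2-hydroxy-4-methoxyphenyl]-3-(diethylamino)-3-(4-methoxyphenyl)prop-2-en-1-one F13 to 8-(2-bromo-5-methoxyphenyl)-5-ethoxy-7-methoxy-2-(4-methoxyphenyl)-4H-chromen-4-one F14.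
- Carbonylative α-arylation of 16 with F14 (Pd(OAc)2, 1,4-bis(diphenylphosphino)butane, DBU, CO, DMSO, 110 °C) would give the diketone 1-[2,4-bis(benzyloxy)-6-hydroxyphenyl]-3-{2-[5-ethoxy-7-methoxy-2-(4-methoxyphenyl)-4-oxo-4H-chromen-8-yl]-4-methoxyphenyl}propane-1,3-dione F15.
- TsOH in toluene would cyclize F15, returning to the route at 26.

Further compounds
F1 | step 4 | 3-ethoxycyclobut-2-en-1-one | CCOC1=CC(=O)C1
F2 | step 4 | 1-bromo-4-methoxy-2-(methoxyethynyl)benzene | COC#Cc1cc(OC)ccc1Br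
F3 | step 4 | 3-ethoxybuta-1,3-dien-1-one | CCOC(=C)C=C=O
F4 | step 4 | racemic 2-(2-bromo-5-methoxyphenyl)-4-(1-ethoxyethenyl)-3-methoxycyclobut-2-en-1-one | COC1=C(c2cc(OC)ccc2Br)C(=O)C1C(=C)OCC
F5 | step 4 | (3E)-2-(2-bromo-5-methoxyphenyl)-5-ethoxy-3-methoxyhexa-1,3,5-trien-1-one | O=C=C(c1cc(OC)ccc1Br)/C(OC)=C\C(=C)OCC
F6 | step 4 | 2-(2-bromo-5-methoxyphenyl)-5-ethoxy-3-methoxycyclohexa-2,4-dien-1-one | O=C1CC(OCC)=CC(OC)=C1c1cc(OC)ccc1Br
F7 | step 7 | 1-bromo-2-[4-ethoxy-2-methoxy-6-(methoxymethoxy)phenyl]-4-methoxybenzene | CCOc1cc(OCOC)c(-c2cc(OC)ccc2Br)c(OC)c1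
F8 | step 7 | 1-[2,4-bis(benzyloxy)-6-hydroxyphenyl]-3-{2-[4-ethoxy-2-methoxy-6-(methoxymethoxy)phenyl]-4-methoxyphenyl}propane-1,3-dione | CCOc1cc(OCOC)c(-c2cc(OC)ccc2C(=O)CC(=O)c2c(O)cc(OCc3ccccc3)cc2OCc2ccccc2)c(OC)c1
F9 | step 10 | 2-(2-bromo-5-methoxyphenyl)-5-ethoxy-6-(hydroxymethyl)-3-methoxyphenol | CCOc1cc(OC)c(-c2cc(OC)ccc2Br)c(O)c1CO
F10 | step 10 | 3-(2-bromo-5-methoxyphenyl)-6-ethoxy-2-hydroxy-4-methoxybenzaldehyde | CCOc1cc(OC)c(-c2cc(OC)ccc2Br)c(O)c1C=O
F11 | step 10 | racemic 1-[3-(2-bromo-5-methoxyphenyl)-6-ethoxy-2-hydroxy-4-methoxyphenyl]-3-(4-methoxyphenyl)prop-2-yn-1-ol | CCOc1cc(OC)c(-c2cc(OC)ccc2Br)c(O)c1C(O)C#Cc1ccc(OC)cc1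
F12 | step 10 | 1-[3-(2-bromo-5-methoxyphenyl)-6-ethoxy-2-hydroxy-4-methoxyphenyl]-3-(4-methoxyphenyl)prop-2-yn-1-one | CCOc1cc(OC)c(-c2cc(OC)ccc2Br)c(O)c1C(=O)C#Cc1ccc(OC)cc1
F13 | step 10 | (2E)-1-[3-(2-bromo-5-methoxyphenyl)-6-ethoxy-2-hydroxy-4-methoxyphenyl]-3-(diethylamino)-3-(4-methoxyphenyl)prop-2-en-1-one | CCOc1cc(OC)c(-c2cc(OC)ccc2Br)c(O)c1C(=O)/C=C(/N(CC)CC)c1ccc(OC)cc1
F14 | step 10 | 8-(2-bromo-5-methoxyphenyl)-5-ethoxy-7-methoxy-2-(4-methoxyphenyl)-4H-chromen-4-one | CCOc1cc(OC)c(-c2cc(OC)ccc2Br)c2oc(-c3ccc(OC)cc3)cc(=O)c12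
F15 | step 10 | 1-[2,4-bis(benzyloxy)-6-hydroxyphenyl]-3-{2-[5-ethoxy-7-methoxy-2-(4-methoxyphenyl)-4-oxo-4H-chromen-8-yl]-4-methoxyphenyl}propane-1,3-dione | CCOc1cc(OC)c(-c2cc(OC)ccc2C(=O)CC(=O)c2c(O)cc(OCc3ccccc3)cc2OCc2ccccc2)c2oc(-c3ccc(OC)cc3)cc(=O)c12
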